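**Plan**

- Retrosynthesis: the oxirane oxygen is taken off C1–C10 first, then the ten-membered ring is opened at C3–C4, the lactone at C6–O and C6–C7, the acrylate unit at C7–C11, and the chain at C9–C10 and C1–C2.
- The C3–C4 cut rests on one feature: C3 is a secondary allylic carbinol carbon bonded to C4, the methyl-bearing carbon of the cis C4=C5 alkene in the ten-membered carbocycle. This bond is what a (Z)-alkenylmetal at C4 forms when it adds to a C3 aldehyde.
- Forward: carbocupration of propyne builds C7–C10 and C1–C3 with the Z C1=C10 alkene. C8 is then oxygenated, and Baylis–Hillman/bromination adds C11–C13. An indium Barbier reaction with (Z)-3-iodobut-2-enal (C4–C6, C15) closes the lactone ring. The isobutyrate goes on, the ten-membered ring closes at C3–C4, and the oxirane comes last.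
- Stereochemistry: C8 comes from L-proline-catalysed α-aminoxylation. C7 and C6 are relayed from C8 in the Barbier step (cis-lactone). C3 comes from the macrocyclic transition state, and C1/C10 from face-selective peracid attack. Alkene geometries come from syn-carbocupration, trans-hydroalumination and retention in the chromium step.

Key step: step 17

Remark: germacrane numbering is used for all intermediates (ring carbons C1–C10, lactone carbonyl C12, exocyclic methylene C13, methyls C14 on C10 and C15 on C4). TBDPS = tert-butyldiphenylsilyl, TES = triethylsilyl.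

**Route**

Step 1
Reactants: 1 2-(2-bromoethyl)-1,3-dioxolane; 2 propyne; 3 oxirane
Product: 7 (3Z)-6-(1,3-dioxolan-2-yl)-4-methylhex-3-en-1-ol, via Grignard reagent 4 (not isolated), via alkylcopper 5 (not isolated), via alkenylcopper 6 (not isolated)
Conditions: Mg, THF, 25 °C; CuBr·SMe2, Et2O/Me2S, −45 °C; propyne, −25 °C; LiC≡C-n-Pr, HMPA, then oxirane, −78 → −20 °C; aq NH4Cl
Reagents that add atoms: none
Why: Grignard formation then Normant carbocupration: the alkylcopper adds syn across propyne with copper on the terminal carbon, and the alkenylcopper opens oxirane with retention, so C9 and C2 end up cis on the C1=C10 alkene (Z).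

Step 2
Reactants: 7 (3Z)-6-(1,3-dioxolan-2-yl)-4-methylhex-3-en-1-ol
Product: 8 tert-butyl{[(3Z)-6-(1,3-dioxolan-2-yl)-4-methylhex-3-en-1-yl]oxy}diphenylsilane
Conditions: TBDPSCl, imidazole, DMF, rt
Reagents that add atoms: tert-butyl(chloro)diphenylsilane CC(C)(C)[Si](Cl)(c1ccccc1)c1ccccc1
Why: Standard silylation of the primary C3 alcohol; the TBDPS ether is chosen because it withstands the acid of step 3 and the mild desilylation of step 13.

Step 3
Reactants: 8 tert-butyl{[(3Z)-6-(1,3-dioxolan-2-yl)-4-methylhex-3-en-1-yl]oxy}diphenylsilane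
Product: 9 (4Z)-7-[(tert-butyldiphenylsilyl)oxy]-4-methylhept-4-enal
Conditions: 1 M aq HCl, THF, rt
Reagents that add atoms: water O
Why: Acid-catalysed acetal hydrolysis frees the C7 aldehyde; the TBDPS ether and the trisubstituted alkene are stable to dilute HCl.

Step 4
Reactants: 9 (4Z)-7-[(tert-butyldiphenylsilyl)oxy]-4-methylhept-4-enal
Product: 11 (2R,4Z)-2-(anilinooxy)-7-[(tert-butyldiphenylsilyl)oxy]-4-methylhept-4-en-1-ol, via anilinooxy aldehyde 10 (not isolated)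
Conditions: PhNO, L-proline (20 mol%), CHCl3, 4 °C; then NaBH4, EtOH, 0 °C
Reagents that add atoms: nitrosobenzene O=Nc1ccccc1
Why: Proline-catalysed α-aminoxylation: the (E)-enamine of 9 attacks the nitroso oxygen through the hydrogen-bonded transition state on the face set by L-proline, which makes C8 R, and NaBH4 reduces the labile aldehyde 10 in the same flask.

Step 5
Reactants: 11 (2R,4Z)-2-(anilinooxy)-7-[(tert-butyldiphenylsilyl)oxy]-4-methylhept-4-en-1-ol
Product: 12 (2R,4Z)-7-[(tert-butyldiphenylsilyl)oxy]-4-methylhept-4-ene-1,2-diol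
Conditions: Zn dust, AcOH/THF, rt
Reagents that add atoms: none
Why: Reductive N–O cleavage by zinc in acetic acid leaves the C8–O bond and its configuration untouched.

Step 6
Reactants: 12 (2R,4Z)-7-[(tert-butyldiphenylsilyl)oxy]-4-methylhept-4-ene-1,2-diol
Product: 13 (2R,4Z)-7-[(tert-butyldiphenylsilyl)oxy]-4-methyl-1,2-bis[(triethylsilyl)oxy]hept-4-ene
Conditions: TESCl, imidazole, CH2Cl2, 0 °C → rt
Reagents that add atoms: chlorotriethylsilane CC[Si](Cl)(CC)CC
Why: Exhaustive silylation of the diol sets up the selective oxidation of step 7 and leaves a non-migrating, poorly leaving oxygen substituent on C8.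

Step 7
Reactants: 13 (2R,4Z)-7-[(tert-butyldiphenylsilyl)oxy]-4-methyl-1,2-bis[(triethylsilyl)oxy]hept-4-ene
Product: 14 (2R,4Z)-7-[(tert-butyldiphenylsilyl)oxy]-4-methyl-2-[(triethylsilyl)oxy]hept-4-enal
Conditions: (COCl)2, DMSO, CH2Cl2, −78 → −40 °C; Et3N, −78 °C → rt
Reagents that add atoms: none
Why: Swern oxidation with oxidative cleavage of the primary TES ether: the chlorosulfonium salt attacks only the unhindered primary silyl ether, so the C7 aldehyde forms directly, the secondary TES and the TBDPS ethers stay, and the low temperature protects C8 from epimerisation.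

Step 8
Reactants: 14 (2R,4Z)-7-[(tert-butyldiphenylsilyl)oxy]-4-methyl-2-[(triethylsilyl)oxy]hept-4-enal; 15 methyl acrylate
Product: 16 methyl (4R,6Z)-9-[(tert-butyldiphenylsilyl)oxy]-3-hydroxy-6-methyl-2-methylidene-4-[(triethylsilyl)oxy]non-6-enoate (both C7 epimers)
Conditions: DABCO, methyl acrylate (neat, excess), rt, several days
Reagents that add atoms: none
Why: Baylis–Hillman reaction: the DABCO–acrylate zwitterion adds to the aldehyde and forms C7–C11; the new C7 carbinol centre needs no control because step 9 makes C7 sp2, and α-silyloxy aldehydes are a known substrate class.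

Step 9
Reactants: 16 methyl (4R,6Z)-9-[(tert-butyldiphenylsilyl)oxy]-3-hydroxy-6-methyl-2-methylidene-4-[(triethylsilyl)oxy]non-6-enoate
Product: 17 methyl (2Z,4R,6Z)-2-(bromomethyl)-9-[(tert-butyldiphenylsilyl)oxy]-6-methyl-4-[(triethylsilyl)oxy]nona-2,6-dienoate
Conditions: NBS, Me2S, CH2Cl2, 0 °C → rt
Reagents that add atoms: N-bromosuccinimide O=C1CCC(=O)N1Br
Why: Bromination with allylic transposition (SN2′) of the Baylis–Hillman alcohol by the bromosulfonium reagent gives the conjugated (Z)-2-(bromomethyl)enoate, the thermodynamically preferred geometry with C8 cis to CH2Br.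

Step 10
Reactants: 18 but-2-yn-1-ol
Product: 20 (2Z)-3-iodobut-2-en-1-ol, via vinylalanate 19 (not isolated)
Conditions: NaAlH2(OCH2CH2OMe)2, THF, 0 °C → rt; then I2, −78 → 0 °C
Reagents that add atoms: iodine II
Why: Hydroxyl-directed trans-hydroalumination puts aluminium on C4 cis to the carbinol carbon (cyclic alanate 19), and iodinolysis proceeds with retention to give the Z iodide.

Step 11
Reactants: 20 (2Z)-3-iodobut-2-en-1-ol
Product: 21 (2Z)-3-iodobut-2-enal
Conditions: MnO2, CH2Cl2, rt, dark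
Reagents that add atoms: none
Why: MnO2 oxidises the allylic alcohol to the enal without touching the alkenyl iodide or its geometry; 21 is used fresh.

Step 12
Reactants: 17 methyl (2Z,4R,6Z)-2-(bromomethyl)-9-[(tert-butyldiphenylsilyl)oxy]-6-methyl-4-[(triethylsilyl)oxy]nona-2,6-dienoate; 21 (2Z)-3-iodobut-2-enal
Product: 24 (4S,5R)-4-[(1R,3Z)-6-[(tert-butyldiphenylsilyl)oxy]-3-methyl-1-[(triethylsilyl)oxy]hex-3-en-1-yl]-5-[(1Z)-2-iodoprop-1-en-1-yl]-3-methylideneoxolan-2-one, via allylindium 22 (not isolated), via hydroxy ester 23 (not isolated)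
Conditions: In powder, THF/H2O (1:1), rt; then PPTS (cat.), toluene, 60 °C
Reagents that add atoms: none
Why: Indium Barbier allylation then lactonisation: the Z-allylindium attacks the aldehyde through C7 in a chair-like six-membered transition state with C8 axial, which gives the syn adduct and hence the cis-lactone, and with H8 eclipsing C7=C11 (A(1,3) strain against the metalated CH2) the aldehyde should bond anti to the C8–C9 bond and syn to the silyloxy group, which sets C7 and C6 relative to C8.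

Step 13
Reactants: 24 (4S,5R)-4-[(1R,3Z)-6-[(tert-butyldiphenylsilyl)oxy]-3-methyl-1-[(triethylsilyl)oxy]hex-3-en-1-yl]-5-[(1Z)-2-iodoprop-1-en-1-yl]-3-methylideneoxolan-2-one
Product: 25 (4R,5R)-4-[(1R,3Z)-6-[(tert-butyldiphenylsilyl)oxy]-1-hydroxy-3-methylhex-3-en-1-yl]-5-[(1Z)-2-iodoprop-1-en-1-yl]-3-methylideneoxolan-2-one
Conditions: AcOH/THF/H2O (3:1:1), rt
Reagents that add atoms: none
Why: Mild acid hydrolysis removes the secondary TES ether while the primary TBDPS ether and the lactone persist.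

Step 14
Reactants: 25 (4R,5R)-4-[(1R,3Z)-6-[(tert-butyldiphenylsilyl)oxy]-1-hydroxy-3-methylhex-3-en-1-yl]-5-[(1Z)-2-iodoprop-1-en-1-yl]-3-methylideneoxolan-2-one; 26 2-methylpropanoyl chloride
Product: 27 (1R,3Z)-6-[(tert-butyldiphenylsilyl)oxy]-1-[(2R,3R)-2-[(1Z)-2-iodoprop-1-en-1-yl]-4-methylidene-5-oxooxolan-3-yl]-3-methylhex-3-en-1-yl 2-methylpropanoate
Conditions: pyridine, DMAP (cat.), CH2Cl2, 0 °C
Reagents that add atoms: none
Why: DMAP-catalysed acylation of the C8 hydroxyl by the acid chloride, done at once so that the free hydroxyl has no time to translactonise.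

Step 15
Reactants: 27 (1R,3Z)-6-[(tert-butyldiphenylsilyl)oxy]-1-[(2R,3R)-2-[(1Z)-2-iodoprop-1-en-1-yl]-4-methylidene-5-oxooxolan-3-yl]-3-methylhex-3-en-1-yl 2-methylpropanoate
Product: 28 (1R,3Z)-6-hydroxy-1-[(2R,3R)-2-[(1Z)-2-iodoprop-1-en-1-yl]-4-methylidene-5-oxooxolan-3-yl]-3-methylhex-3-en-1-yl 2-methylpropanoate
Conditions: HF·pyridine, pyridine, THF, 0 °C → rt
Reagents that add atoms: none
Why: Fluoride cleavage of the primary TBDPS ether under buffered conditions that spare the isobutyrate, the α-methylene lactone and the alkenyl iodide.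

Step 16
Reactants: 28 (1R,3Z)-6-hydroxy-1-[(2R,3R)-2-[(1Z)-2-iodoprop-1-en-1-yl]-4-methylidene-5-oxooxolan-3-yl]-3-methylhex-3-en-1-yl 2-methylpropanoate
Product: 29 (1R,3Z)-1-[(2R,3R)-2-[(1Z)-2-iodoprop-1-en-1-yl]-4-methylidene-5-oxooxolan-3-yl]-3-methyl-6-oxohex-3-en-1-yl 2-methylpropanoate
Conditions: Dess–Martin periodinane, NaHCO3, CH2Cl2, 0 °C
Reagents that add atoms: none
Why: Dess–Martin oxidation under bicarbonate buffer gives the β,γ-unsaturated C3 aldehyde without moving the C1=C10 alkene into conjugation; 29 is used at once.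

Step 17
Reactants: 29 (1R,3Z)-1-[(2R,3R)-2-[(1Z)-2-iodoprop-1-en-1-yl]-4-methylidene-5-oxooxolan-3-yl]-3-methyl-6-oxohex-3-en-1-yl 2-methylpropanoate
Product: 31 (1(10)Z,3S,4Z,6S,7R,8R)-3-hydroxy-8-(2-methylpropanoyloxy)germacra-1(10),4,11(13)-trien-12,6-olide, via alkenylchromium 30 (not isolated)
Conditions: CrCl2 (excess), NiCl2 (cat.), degassed DMSO, rt, slow addition of 29 to about 2 mM; aq work-up
Reagents that add atoms: none
Why: CrCl2 reduces NiCl2 to zerovalent nickel, which inserts into the C4–I bond with retention of the Z geometry; transmetalation to trivalent chromium gives alkenylchromium 30, which adds 1,2 to the chromium-activated C3 aldehyde and forms C3–C4. The closest known reaction type is the intramolecular Nozaki–Hiyama–Kishi alkenyl iodide–aldehyde coupling to medium-ring allylic alcohols. The ten-membered carbocycle (C1–C10) closes by 10-exo-trig attack of C4 on the C3 carbonyl carbon, helped by the cis-fused lactone and the two Z alkenes, which fold the chain and bring C3 near C4. The new stereocentre C3 is under substrate control by the macrocyclic transition state: the chromium-bound carbonyl oxygen should point to the outside of the forming ring on the side that carries O6 and O8, which corresponds to 3S. The step needs chemoselectivity for the aldehyde over the lactone, the isobutyrate and the enoate, which the low basicity and aldehyde preference of alkenylchromium secure, and it needs ring closure to outrun oligomerisation, which slow addition at high dilution secures.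

Step 18
Reactants: 31 (1(10)Z,3S,4Z,6S,7R,8R)-3-hydroxy-8-(2-methylpropanoyloxy)germacra-1(10),4,11(13)-trien-12,6-olide
Product: 32 (1R,3S,4Z,6S,7R,8R,10S)-1,10-epoxy-3-hydroxy-8-(2-methylpropanoyloxy)germacra-4,11(13)-dien-12,6-olide
Conditions: mCPBA (1 equiv), aq NaHCO3, CH2Cl2, −20 → 0 °C
Reagents that add atoms: 3-chloroperoxybenzoic acid OOC(=O)c1cccc(Cl)c1
Why: Prilezhaev epoxidation: the peracid takes the most electron-rich alkene (C1=C10; C4=C5 is deactivated by two allylic C–O bonds and C11=C13 by the carbonyl), adds syn so that C2 and C9 stay cis, and should attack the face of the Z alkene on the side of the C3 hydroxyl (hydrogen bond to the peracid), which gives 1R,10S.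

**Compound list**

1 | 2-(2-bromoethyl)-1,3-dioxolane | BrCCC1OCCO1 | starting material
2 | propyne | CC#C | starting material
3 | oxirane | C1CO1 | starting material
4 | [2-(1,3-dioxolan-2-yl)ethyl]magnesium bromide (Grignard reagent; not isolated) | Br[Mg]CCC1OCCO1 | intermediate
5 | [2-(1,3-dioxolan-2-yl)ethyl]copper (alkylcopper; not isolated) | [Cu]CCC1OCCO1 | intermediate
6 | [(1Z)-5-(1,3-dioxolan-2-yl)-2-methylpent-1-en-1-yl]copper (alkenylcopper; not isolated) | [Cu]/C=C(/C)CCC1OCCO1 | intermediate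
7 | (3Z)-6-(1,3-dioxolan-2-yl)-4-methylhex-3-en-1-ol | OCC/C=C(/C)CCC1OCCO1 | intermediate
8 | tert-butyl{[(3Z)-6-(1,3-dioxolan-2-yl)-4-methylhex-3-en-1-yl]oxy}diphenylsilane | CC(C)(C)[Si](OCC/C=C(/C)CCC1OCCO1)(c2ccccc2)c3ccccc3 | intermediate
9 | (4Z)-7-[(tert-butyldiphenylsilyl)oxy]-4-methylhept-4-enal | O=CCC/C(C)=C\CCO[Si](c1ccccc1)(c2ccccc2)C(C)(C)C | intermediate
10 | (2R,4Z)-2-(anilinooxy)-7-[(tert-butyldiphenylsilyl)oxy]-4-methylhept-4-enal (not isolated) | O=C[C@H](ONc1ccccc1)C/C(C)=C\CCO[Si](c2ccccc2)(c3ccccc3)C(C)(C)C | intermediate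
11 | (2R,4Z)-2-(anilinooxy)-7-[(tert-butyldiphenylsilyl)oxy]-4-methylhept-4-en-1-ol | OC[C@H](ONc1ccccc1)C/C(C)=C\CCO[Si](c2ccccc2)(c3ccccc3)C(C)(C)C | intermediate
12 | (2R,4Z)-7-[(tert-butyldiphenylsilyl)oxy]-4-methylhept-4-ene-1,2-diol | OC[C@H](O)C/C(C)=C\CCO[Si](c1ccccc1)(c2ccccc2)C(C)(C)C | intermediate
13 | (2R,4Z)-7-[(tert-butyldiphenylsilyl)oxy]-4-methyl-1,2-bis[(triethylsilyl)oxy]hept-4-ene | CC[Si](CC)(CC)OC[C@H](O[Si](CC)(CC)CC)C/C(C)=C\CCO[Si](c1ccccc1)(c2ccccc2)C(C)(C)C | intermediate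
14 | (2R,4Z)-7-[(tert-butyldiphenylsilyl)oxy]-4-methyl-2-[(triethylsilyl)oxy]hept-4-enal | O=C[C@H](O[Si](CC)(CC)CC)C/C(C)=C\CCO[Si](c1ccccc1)(c2ccccc2)C(C)(C)C | intermediate
15 | methyl acrylate | C=CC(=O)OC | starting material
16 | methyl (4R,6Z)-9-[(tert-butyldiphenylsilyl)oxy]-3-hydroxy-6-methyl-2-methylidene-4-[(triethylsilyl)oxy]non-6-enoate (both C7 epimers) | C=C(C(=O)OC)C(O)[C@H](O[Si](CC)(CC)CC)C/C(C)=C\CCO[Si](c1ccccc1)(c2ccccc2)C(C)(C)C | intermediate
17 | methyl (2Z,4R,6Z)-2-(bromomethyl)-9-[(tert-butyldiphenylsilyl)oxy]-6-methyl-4-[(triethylsilyl)oxy]nona-2,6-dienoate | COC(=O)/C(CBr)=C/[C@H](O[Si](CC)(CC)CC)C/C(C)=C\CCO[Si](c1ccccc1)(c2ccccc2)C(C)(C)C | intermediate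
18 | but-2-yn-1-ol | CC#CCO | starting material
19 | sodium 2,2-bis(2-methoxyethoxy)-3-methyl-2,5-dihydro-1,2-oxaaluminol-2-uide (vinylalanate; not isolated) | CC1=CCO[Al-]1(OCCOC)OCCOC.[Na+] | intermediate
20 | (2Z)-3-iodobut-2-en-1-ol | C/C(I)=C/CO | intermediate
21 | (2Z)-3-iodobut-2-enal | C/C(I)=C/C=O | intermediate
22 | methyl (2Z,4R,6Z)-9-[(tert-butyldiphenylsilyl)oxy]-2-[(dibromoindiganyl)methyl]-6-methyl-4-[(triethylsilyl)oxy]nona-2,6-dienoate (allylindium; not isolated) | COC(=O)/C(C[In](Br)Br)=C/[C@H](O[Si](CC)(CC)CC)C/C(C)=C\CCO[Si](c1ccccc1)(c2ccccc2)C(C)(C)C | intermediate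
23 | methyl 2-[(2Z,4R,5S,6R,8Z)-11-[(tert-butyldiphenylsilyl)oxy]-4-hydroxy-2-iodo-8-methyl-6-[(triethylsilyl)oxy]undeca-2,8-dien-5-yl]prop-2-enoate (hydroxy ester; not isolated) | C=C(C(=O)OC)[C@@H]([C@@H](O)/C=C(/C)I)[C@H](O[Si](CC)(CC)CC)C/C(C)=C\CCO[Si](c1ccccc1)(c2ccccc2)C(C)(C)C | intermediate
24 | (4S,5R)-4-[(1R,3Z)-6-[(tert-butyldiphenylsilyl)oxy]-3-methyl-1-[(triethylsilyl)oxy]hex-3-en-1-yl]-5-[(1Z)-2-iodoprop-1-en-1-yl]-3-methylideneoxolan-2-one | C=C1C(=O)O[C@@H](/C=C(/C)I)[C@H]1[C@H](O[Si](CC)(CC)CC)C/C(C)=C\CCO[Si](c2ccccc2)(c3ccccc3)C(C)(C)C | intermediate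
25 | (4R,5R)-4-[(1R,3Z)-6-[(tert-butyldiphenylsilyl)oxy]-1-hydroxy-3-methylhex-3-en-1-yl]-5-[(1Z)-2-iodoprop-1-en-1-yl]-3-methylideneoxolan-2-one | C=C1C(=O)O[C@@H](/C=C(/C)I)[C@H]1[C@H](O)C/C(C)=C\CCO[Si](c2ccccc2)(c3ccccc3)C(C)(C)C | intermediate
26 | 2-methylpropanoyl chloride (isobutyryl chloride) | CC(C)C(Cl)=O | starting material
27 | (1R,3Z)-6-[(tert-butyldiphenylsilyl)oxy]-1-[(2R,3R)-2-[(1Z)-2-iodoprop-1-en-1-yl]-4-methylidene-5-oxooxolan-3-yl]-3-methylhex-3-en-1-yl 2-methylpropanoate | C=C1C(=O)O[C@@H](/C=C(/C)I)[C@H]1[C@H](OC(=O)C(C)C)C/C(C)=C\CCO[Si](c2ccccc2)(c3ccccc3)C(C)(C)C | intermediate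
28 | (1R,3Z)-6-hydroxy-1-[(2R,3R)-2-[(1Z)-2-iodoprop-1-en-1-yl]-4-methylidene-5-oxooxolan-3-yl]-3-methylhex-3-en-1-yl 2-methylpropanoate | C=C1C(=O)O[C@@H](/C=C(/C)I)[C@H]1[C@H](OC(=O)C(C)C)C/C(C)=C\CCO | intermediate
29 | (1R,3Z)-1-[(2R,3R)-2-[(1Z)-2-iodoprop-1-en-1-yl]-4-methylidene-5-oxooxolan-3-yl]-3-methyl-6-oxohex-3-en-1-yl 2-methylpropanoate | C=C1C(=O)O[C@@H](/C=C(/C)I)[C@H]1[C@H](OC(=O)C(C)C)C/C(C)=C\CC=O | intermediate
30 | C4-dichlorochromio analogue of 29 (alkenylchromium dichloride with trivalent chromium; not isolated) | C=C1C(=O)O[C@@H](/C=C(/C)[Cr](Cl)Cl)[C@H]1[C@H](OC(=O)C(C)C)C/C(C)=C\CC=O | intermediate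
31 | (1(10)Z,3S,4Z,6S,7R,8R)-3-hydroxy-8-(2-methylpropanoyloxy)germacra-1(10),4,11(13)-trien-12,6-olide | C=C1C(=O)O[C@H]2/C=C(/C)[C@@H](O)C/C=C(/C)C[C@@H](OC(=O)C(C)C)[C@@H]12 | intermediate
32 | (1R,3S,4Z,6S,7R,8R,10S)-1,10-epoxy-3-hydroxy-8-(2-methylpropanoyloxy)germacra-4,11(13)-dien-12,6-olide | C=C1C(=O)O[C@H]2/C=C(/C)[C@@H](O)C[C@H]3O[C@@]3(C)C[C@@H](OC(=O)C(C)C)[C@@H]12 | target

**Counts**

Total step count: 18.
Longest linear sequence: 16 steps (steps 1–9 and 12–18, from 1).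

**Steps most likely to fail**

Step 17 (ring closure at C3–C4). The alkenylchromium may add to the wrong face of the C3 aldehyde, because the C3 configuration rests only on the conformation of the closing ring. The fallback sets out from 29 and comes back at 31. The closure is run as in step 17 and the alcohol formed, the 3-epimer (1(10)Z,3R,4Z,6S,7R,8R)-3-hydroxy-8-(2-methylpropanoyloxy)germacra-1(10),4,11(13)-trien-12,6-olide F1, is oxidised with MnO2 in CH2Cl2 to the 3-oxo compound (1(10)Z,4Z,6S,7R,8R)-8-(2-methylpropanoyloxy)-3-oxogermacra-1(10),4,11(13)-trien-12,6-olide F2. Corey–Bakshi–Shibata reduction of F2 with the (R)-oxazaborolidine and catecholborane at low temperature then sets 3S under reagent control (alkenyl C4 as the large group) and gives 31.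

Step 12 (indium Barbier reaction). The aldehyde may bond to C7 on the face anti to the C8 silyloxy group, which would give the cis-lactone with the wrong C7/C8 relationship. The fallback turns that preference to use by working in the 8-epi series and inverting C8 at the esterification. It sets out from 9 and comes back at 27.
- Step 4 is run with D-proline: the aldehyde (2S,4Z)-2-(anilinooxy)-7-[(tert-butyldiphenylsilyl)oxy]-4-methylhept-4-enal F3 is reduced in the flask to (2S,4Z)-2-(anilinooxy)-7-[(tert-butyldiphenylsilyl)oxy]-4-methylhept-4-en-1-ol F4.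
- Steps 5–9 are repeated unchanged: Zn/AcOH gives (2S,4Z)-7-[(tert-butyldiphenylsilyl)oxy]-4-methylhept-4-ene-1,2-diol F5, and silylation gives (2S,4Z)-7-[(tert-butyldiphenylsilyl)oxy]-4-methyl-1,2-bis[(triethylsilyl)oxy]hept-4-ene F6. Swern oxidation gives (2S,4Z)-7-[(tert-butyldiphenylsilyl)oxy]-4-methyl-2-[(triethylsilyl)oxy]hept-4-enal F7, and the Baylis–Hillman reaction gives methyl (4S,6Z)-9-[(tert-butyldiphenylsilyl)oxy]-3-hydroxy-6-methyl-2-methylidene-4-[(triethylsilyl)oxy]non-6-enoate F8. NBS/Me2S then gives methyl (2Z,4S,6Z)-2-(bromomethyl)-9-[(tert-butyldiphenylsilyl)oxy]-6-methyl-4-[(triethylsilyl)oxy]nona-2,6-dienoate F9.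
- Indium and 21 convert F9 through the allylindium methyl (2Z,4S,6Z)-9-[(tert-butyldiphenylsilyl)oxy]-2-[(dibromoindiganyl)methyl]-6-methyl-4-[(triethylsilyl)oxy]nona-2,6-dienoate F10 and the hydroxy ester methyl 2-[(2Z,4R,5S,6S,8Z)-11-[(tert-butyldiphenylsilyl)oxy]-4-hydroxy-2-iodo-8-methyl-6-[(triethylsilyl)oxy]undeca-2,8-dien-5-yl]prop-2-enoate F11 into the lactone (4S,5R)-4-[(1S,3Z)-6-[(tert-butyldiphenylsilyl)oxy]-3-methyl-1-[(triethylsilyl)oxy]hex-3-en-1-yl]-5-[(1Z)-2-iodoprop-1-en-1-yl]-3-methylideneoxolan-2-one F12. This has C6 and C7 as in 24 and C8 inverted.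
- Aqueous acetic acid gives (4R,5R)-4-[(1S,3Z)-6-[(tert-butyldiphenylsilyl)oxy]-1-hydroxy-3-methylhex-3-en-1-yl]-5-[(1Z)-2-iodoprop-1-en-1-yl]-3-methylideneoxolan-2-one F13. Mitsunobu esterification of F13 with 2-methylpropanoic acid (PPh3, DIAD, toluene) inverts C8 and gives 27.

Step 18 (epoxidation). The peracid may attack the other face of the C1=C10 alkene, or the free C3 hydroxyl may steer some oxidant to C4=C5. The fallback delivers the oxirane oxygen to the opposite face by the halohydrin route. It sets out from 31 and comes back at 32.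
- The C3 hydroxyl is silylated (TESCl, imidazole) to (1(10)Z,3S,4Z,6S,7R,8R)-8-(2-methylpropanoyloxy)-3-[(triethylsilyl)oxy]germacra-1(10),4,11(13)-trien-12,6-olide F14, which also removes any hydroxyl direction towards C4=C5.
- NBS in aqueous THF forms the bromonium ion on the exposed face and water opens it at tertiary C10 from the other face. This gives the bromohydrin (1S,3S,4Z,6S,7R,8R,10S)-1-bromo-10-hydroxy-8-(2-methylpropanoyloxy)-3-[(triethylsilyl)oxy]germacra-4,11(13)-dien-12,6-olide F15.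
- DBU in CH2Cl2 closes the oxirane with inversion at C1 to (1R,3S,4Z,6S,7R,8R,10S)-1,10-epoxy-8-(2-methylpropanoyloxy)-3-[(triethylsilyl)oxy]germacra-4,11(13)-dien-12,6-olide F16, and HF·pyridine removes the silyl group to give 32.

Further compounds
F1 | step 17 | (1(10)Z,3R,4Z,6S,7R,8R)-3-hydroxy-8-(2-methylpropanoyloxy)germacra-1(10),4,11(13)-trien-12,6-olide | C=C1C(=O)O[C@H]2/C=C(/C)[C@H](O)C/C=C(/C)C[C@@H](OC(=O)C(C)C)[C@@H]12
F2 | step 17 | (1(10)Z,4Z,6S,7R,8R)-8-(2-methylpropanoyloxy)-3-oxogermacra-1(10),4,11(13)-trien-12,6-olide | C=C1C(=O)O[C@H]2/C=C(/C)C(=O)C/C=C(/C)C[C@@H](OC(=O)C(C)C)[C@@H]12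
F3 | step 12 | (2S,4Z)-2-(anilinooxy)-7-[(tert-butyldiphenylsilyl)oxy]-4-methylhept-4-enal | O=C[C@@H](ONc1ccccc1)C/C(C)=C\CCO[Si](c2ccccc2)(c3ccccc3)C(C)(C)C
F4 | step 12 | (2S,4Z)-2-(anilinooxy)-7-[(tert-butyldiphenylsilyl)oxy]-4-methylhept-4-en-1-ol | OC[C@@H](ONc1ccccc1)C/C(C)=C\CCO[Si](c2ccccc2)(c3ccccc3)C(C)(C)C
F5 | step 12 | (2S,4Z)-7-[(tert-butyldiphenylsilyl)oxy]-4-methylhept-4-ene-1,2-diol | OC[C@@H](O)C/C(C)=C\CCO[Si](c1ccccc1)(c2ccccc2)C(C)(C)C
F6 | step 12 | (2S,4Z)-7-[(tert-butyldiphenylsilyl)oxy]-4-methyl-1,2-bis[(triethylsilyl)oxy]hept-4-ene | CC[Si](CC)(CC)OC[C@@H](O[Si](CC)(CC)CC)C/C(C)=C\CCO[Si](c1ccccc1)(c2ccccc2)C(C)(C)C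
F7 | step 12 | (2S,4Z)-7-[(tert-butyldiphenylsilyl)oxy]-4-methyl-2-[(triethylsilyl)oxy]hept-4-enal | O=C[C@@H](O[Si](CC)(CC)CC)C/C(C)=C\CCO[Si](c1ccccc1)(c2ccccc2)C(C)(C)C
F8 | step 12 | methyl (4S,6Z)-9-[(tert-butyldiphenylsilyl)oxy]-3-hydroxy-6-methyl-2-methylidene-4-[(triethylsilyl)oxy]non-6-enoate | C=C(C(=O)OC)C(O)[C@@H](O[Si](CC)(CC)CC)C/C(C)=C\CCO[Si](c1ccccc1)(c2ccccc2)C(C)(C)C
F9 | step 12 | methyl (2Z,4S,6Z)-2-(bromomethyl)-9-[(tert-butyldiphenylsilyl)oxy]-6-methyl-4-[(triethylsilyl)oxy]nona-2,6-dienoate | COC(=O)/C(CBr)=C/[C@@H](O[Si](CC)(CC)CC)C/C(C)=C\CCO[Si](c1ccccc1)(c2ccccc2)C(C)(C)C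
F10 | step 12 | methyl (2Z,4S,6Z)-9-[(tert-butyldiphenylsilyl)oxy]-2-[(dibromoindiganyl)methyl]-6-methyl-4-[(triethylsilyl)oxy]nona-2,6-dienoate | COC(=O)/C(C[In](Br)Br)=C/[C@@H](O[Si](CC)(CC)CC)C/C(C)=C\CCO[Si](c1ccccc1)(c2ccccc2)C(C)(C)C
F11 | step 12 | methyl 2-[(2Z,4R,5S,6S,8Z)-11-[(tert-butyldiphenylsilyl)oxy]-4-hydroxy-2-iodo-8-methyl-6-[(triethylsilyl)oxy]undeca-2,8-dien-5-yl]prop-2-enoate | C=C(C(=O)OC)[C@@H]([C@@H](O)/C=C(/C)I)[C@@H](O[Si](CC)(CC)CC)C/C(C)=C\CCO[Si](c1ccccc1)(c2ccccc2)C(C)(C)C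
F12 | step 12 | (4S,5R)-4-[(1S,3Z)-6-[(tert-butyldiphenylsilyl)oxy]-3-methyl-1-[(triethylsilyl)oxy]hex-3-en-1-yl]-5-[(1Z)-2-iodoprop-1-en-1-yl]-3-methylideneoxolan-2-one | C=C1C(=O)O[C@@H](/C=C(/C)I)[C@H]1[C@@H](O[Si](CC)(CC)CC)C/C(C)=C\CCO[Si](c2ccccc2)(c3ccccc3)C(C)(C)C
F13 | step 12 | (4R,5R)-4-[(1S,3Z)-6-[(tert-butyldiphenylsilyl)oxy]-1-hydroxy-3-methylhex-3-en-1-yl]-5-[(1Z)-2-iodoprop-1-en-1-yl]-3-methylideneoxolan-2-one | C=C1C(=O)O[C@@H](/C=C(/C)I)[C@H]1[C@@H](O)C/C(C)=C\CCO[Si](c2ccccc2)(c3ccccc3)C(C)(C)C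
F14 | step 18 | (1(10)Z,3S,4Z,6S,7R,8R)-8-(2-methylpropanoyloxy)-3-[(triethylsilyl)oxy]germacra-1(10),4,11(13)-trien-12,6-olide | C=C1C(=O)O[C@H]2/C=C(/C)[C@@H](O[Si](CC)(CC)CC)C/C=C(/C)C[C@@H](OC(=O)C(C)C)[C@@H]12
F15 | step 18 | (1S,3S,4Z,6S,7R,8R,10S)-1-bromo-10-hydroxy-8-(2-methylpropanoyloxy)-3-[(triethylsilyl)oxy]germacra-4,11(13)-dien-12,6-olide | C=C1C(=O)O[C@H]2/C=C(/C)[C@@H](O[Si](CC)(CC)CC)C[C@H](Br)[C@@](C)(O)C[C@@H](OC(=O)C(C)C)[C@@H]12
F16 | step 18 | (1R,3S,4Z,6S,7R,8R,10S)-1,10-epoxy-8-(2-methylpropanoyloxy)-3-[(triethylsilyl)oxy]germacra-4,11(13)-dien-12,6-olide | C=C1C(=O)O[C@H]2/C=C(/C)[C@@H](O[Si](CC)(CC)CC)C[C@H]3O[C@@]3(C)C[C@@H](OC(=O)C(C)C)[C@@H]12
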